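Readings and results were generated by integration for substances that don't exist, and the scatter is random.

3 questions stand on this flask, and the last two hang on one ratio.

in all of them: starting material 39 mM
- east: coupling partner 66 mM; run made earlier
- north-east: coupling partner 100 mM; run made earlier
- flask: coupling partner 46.8 mM; time 5.0 d

| run | time / d | isomer of the product / % | target / % | starting material / % |
|---|---|---|---|---|
| east | 0.250 | 17.3 | 15.4 | 50.2 |
| east | 0.417 | 24.1 | 13.6 | 34.8 |
| east | 0.625 | 31.8 | 9.1 | 23.1 |
| east | 1.04 | 36.7 | 3.4 | 10.7 |
| east | 1.67 | 39.5 | 1.2 | 5.0 |
| east | 3.00 | 40.0 | 1.7 | 1.0 |
| north-east | 0.208 | 19.6 | 20.0 | 41.7 |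
| north-east | 0.625 | 37.2 | 8.4 | 9.3 |
| north-east | 1.04 | 41.2 | 2.7 | 3.0 |
| north-east | 1.67 | 41.6 | 0 | 0.4 |
| north-east | 2.50 | 40.8 | 0.5 | 0 |
| north-east | 3.00 | 39.7 | 0.2 | 0.1 |

(scatter of a reading: 0.5 percentage points)

- the earlier runs were read with a standard deviation of 0.5 percentage points

* share of isomer of the product in isomer of the product plus target at 1.0 h
* share of isomer of the product in isomer of the product plus target at 5.0 d
* which of isomer of the product and target there is more of at 5.0 d

In both runs starting material and coupling partner give target and isomer of the product, but at 3.00 d the east run shows 42.7 % of the charge, so target appears to drain into something unread. Its fall in the north-east run, with some feed still running, reads as a time constant of 0.366 d.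

My reckoning takes two extreme flasks. With the drain frozen, the early split stands. With the drain finished, target is a fixed fraction of isomer, the tail ratio: target over isomer in the north-east tail, where starting material reads 0.1 %, a quasi-steady state. It comes to 0.870 %, a rough reading, since those target readings stand near the scatter.

| extreme | target over isomer | isomer share |
|---|---|---|
| drain frozen, reading at 0.208 d | 102 % | 49.5 % |
| drain finished | 0.870 % | 99.1 % |

At 1.0 h, far shorter than the time constant, the flask sits near the first row, below that later reading. At 5.0 d, far longer, it sits near the second; its partner charge is smaller than in the north-east run, which supplied the ratio, so feed should linger longer and the share should stand slightly under that row.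

The forecast gives 35 %, 99 % and isomer of the product ahead, and holds that “the target is draining to something unseen”.

The flask gives 36.1 % and 98.8 %, with isomer of the product ahead at 36.9 % against 0.432 % of target. At 5.00 d, 2.6 % of the starting material is left. The tail ratio on that isomer gives 0.321 % of target, so the flask holds more target than the ratio gives, and its share reads 98.8 % against the 99.1 % of the second row.

    intermediate ⇌ target (K = 7.50, k = 0.850 h⁻¹)
    intermediate ⇌ isomer of the product (K = 160, k = 0.430 h⁻¹)
    target → over-reaction product (k = 0.200 h⁻¹)
    starting material + coupling partner → intermediate + released group (k = 2.10 M⁻¹ h⁻¹)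

With 19 mM of coupling partner, the tail ratio on that neighbour's 18.4 % of isomer gives 0.160 % of target and a share of 99.1 %. Computed, that neighbour holds 0.163 % of target and a share of 99.1 %, with 0.33 % of its partner left.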